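**Compound numbers used throughout:** 1–9 diene branch, 10 quinone, 11–14 bicyclic core, 15–19 side chain, 20–26 coupled series (26 = target). Carbon atoms are named by labdane numbering (ring A = C1–C5, C10; ring B = C5–C10; C19 = CH2O on C4; C20 = methyl on C10).

## Analysis of the target

The target 26 is a labdane: a trans-fused decalin with a tetrasubstituted C8=C9 double bond in ring B, whose C9 carries a two-carbon chain ending in a β-substituted butenolide (C13–C16, carbonyl at C15). All five stereocentres sit on the decalin: C10 (β-methyl), C5 (α-H, trans to that methyl), C4 (β-CH2OH and α-methyl), C2 (α-OH) and C6 (α-OH). C19 and the C10 methyl are syn-diaxial on ring A, and both secondary hydroxyls are equatorial, on the face opposite to these two groups. The butenolide does not tolerate strong nucleophiles or electron-transfer reductants, the tetrasubstituted alkene is open to electrophilic oxidants and can slip into conjugation with a C6 carbonyl, and the C6 oxygen is wedged between both quaternary carbons. The difficulty lies in the two quaternary carbons C4 and C10 and their relative configuration, in placing the alkene at C8=C9 and nowhere else, and in the equatorial alcohols at C2 and C6, which a hydride entering from the open α face does not give. The strategy rests on ring B: oxygen at C6, an sp2 C9 that can be traced to a carbonyl, and methyl groups on C8 and C10 are the substitution pattern of 2,6-dimethyl-1,4-benzoquinone 10. Ring A (C1–C4 with oxygen at C2) is then the cyclohexene that a 2-silyloxy diene lays across the C5=C10 bond of that quinone, so that the adduct already holds the oxygens at C2, C6 and C9, both ring methyls and both quaternary carbons.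

## Retrosynthetic reasoning

**Butenolide (26 back to 22).** No skeletal bond is cut; C15 and C16 change oxidation level. The lactone is the most fragile group, so it is carried as the 3-substituted furan of triol 22, which survives organometallics, fluoride and dissolving metal. The forward chemistry must oxidise the furan so that C15, the α-carbon remote from the chain, becomes the carbonyl (hydroxybutenolide 24), and then reduce C16 from hemiacetal to CH2 without touching C8=C9.

**C2 and C6 carbinols and the C19 hydroxyl (22 back to 21 and 20).** The C2–H and C6–H bonds and the benzyl C–O bond are disconnected. Both alcohols are the equatorial, thermodynamic epimers, so the two ketones of 21 are reduced together by electron transfer under equilibrating protonation, which also removes the benzyl group. Diketone 21 comes from 20 by hydrolysis of the C2 silyl enol ether, which doubles as the protecting group of the C2 carbonyl from the cycloaddition onward.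

**C9–C11 bond (20 back to 14 and 19).** This cut leaves ring B with an oxygen on C9, the quinone pattern, and the enol triflate of 14 fixes the double bond at C8=C9. Addition of a carbon nucleophile to a C9 carbonyl was not used, because in ene-dione 12 the C6 carbonyl is the less hindered one and carries an acidic C5–H. The side chain comes from organozinc 19, made from iodide 18, alcohol 17 and bromofuran 15. The forward step must couple an sp3 carbon to a hindered, tetrasubstituted enol triflate without base, since the C7 protons lie between ketone and alkene.

**C9 enol triflate (14 back to 12).** The C7–H bond is disconnected. Hydride addition to C7, the only unsubstituted β-carbon of the ene-dione, generates the C9 enolate regiospecifically, and O-trapping gives 14 with the C6 carbonyl left as a ketone. The forward step must deliver hydride to C7 and not to C8 or to the C6 carbonyl.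

**C5 configuration (12 back to 11).** The cycloaddition can only give the cis ring fusion. C5 is α to the C6 carbonyl and is inverted by enolisation while ring B is still an ene-dione and no other stereocentre is at risk.

**Ring A (11 back to 9 and 10).** The C1–C10 and C4–C5 bonds are cut. This is the only cut that makes both quaternary carbons while bonding each of them to a less substituted carbon, and it reduces the bicycle to a purchased quinone and a five-carbon diene. The forward reaction must be regioselective (C1 to C10), endo and face-selective, and must pass the Z geometry of 9 on to C4.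

**Diene (9 back to 1).** Diene 9 is the O-silylated kinetic enolate of enone 7, which comes from amide 6 and ester 5. Ester 5 is cut at the C4–methyl bond to ynoate 3, made from alkyne 1. Because the alkene geometry of 9 becomes the configuration of C4, it is made by a stereospecific syn-carbocupration of 3 and not by a carbonyl olefination, which would give an E/Z mixture that has to be separated.

## Alternatives that were turned down

**Alternative 1: intramolecular Diels–Alder reaction of a nitro triene.** The C5–C10 and C6–C7 bonds are cut. On heating, the open-chain triene A2 would add its C7=C8–C9=C10 diene to the C5=C6 nitroalkene and give the trans-fused nitro octalin A1, closing both rings at once. In its favour, the C8=C9 alkene and the furylethyl chain are in place at the moment of cyclisation, so no cross-coupling is needed, and the nitro group marks C6 for later conversion to oxygen. On these two points it is stronger than the chosen route. Against it, the diene of A2 is fully substituted at C8, C9 and C10 and must place a methyl on the inside position to reach the s-cis form, while the new C5–C10 bond joins a quaternary carbon to a carbon next to the second quaternary centre. Three new stereocentres would have to follow from C2 and C4 on a flexible tether, and A2 itself needs an enantioselective synthesis of the C4 quaternary centre and a geometrically defined tetrasubstituted diene. The quinone route offers instead a purchased dienophile, a diene of defined geometry in five steps, catalyst control of the absolute configuration, and bond formation that never crowds the two quaternary carbons against each other.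

**Alternative 2: Ramberg–Bäcklund ring contraction.** The C8=C9 double bond is cut. The seven-membered cyclic sulfone A4 would be halogenated at an α-carbon in situ under strongly basic conditions and closed to an episulfone, whose loss of SO2 gives the tris(methoxymethyl) ether A3. Its strength is that the alkene position is fixed beyond doubt and formed late, which matches what the enol triflate achieves in the chosen route. Against it, the contraction would have to form a tetrasubstituted alkene from two secondary α-carbons, one of them next to quaternary C10, which is the least favourable case for halogenation and episulfone closure. A4 already contains ring A and all five stereocentres, so the approach leaves the real problem, the C4/C10 pair, to other chemistry and adds the construction of two hindered C–S bonds. Three acetal groups must finally be removed with acid in the presence of a furan-derived unit. The chosen route builds the stereocentres and the alkene position from the same cycloadduct.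

**Alternative 3: oxidative enolate coupling at C3–C4.** The C3–C4 bond is cut. The keto ester A6 would be converted into its dienolate (ketone methyl and ester α-carbon), and a one-electron oxidant of the Fe(acac)3 type would join C3 to C4, closing ring A and giving A5. It creates the C4 quaternary centre and ring A in one step, with C19 already at the ester level and ring B complete, and in directness at C4 it is equal to the cycloaddition. Against it, the configuration of C4 (C19 β or α) depends on enolate geometry and on a radical or organometallic closure for which the substrate offers no clear bias. Ketone enolisation toward C1 and intermolecular coupling compete. A6 needs C5, C6 and C10 set on a cyclohexene bearing a quaternary carbon, which costs many steps before the key reaction. The quinone route sets C4 stereospecifically from alkene geometry and C10 and C5 in the same step.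

Key step: step 6

Assumption: the (R)-configured oxazaborolidinium catalyst (from Cc1ccccc1B1OC(c2ccccc2)(c2ccccc2)[C@H]2CCCN12 and Tf2NH) is taken to shield the quinone face that must stay closed, by analogy with its known sense of induction for acrylates bound through the α-C–H; if the sense proved opposite, the mirror-image catalyst would be used and nothing else would change.

## Steps

Step 1
Reactants: 1 benzyl propargyl ether
Product: 3 methyl 4-(benzyloxy)but-2-ynoate, via lithium acetylide 2 (not isolated)
Conditions: n-BuLi, THF, −78 °C; ClCO2Me, −78 to 0 °C
Reagents that add atoms: methyl chloroformate, COC(=O)Cl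
Why: Deprotonation of the terminal alkyne and C-acylation of the lithium acetylide with a chloroformate; the benzyl ether is inert.

Step 2
Reactants: 3 methyl 4-(benzyloxy)but-2-ynoate
Product: 5 methyl (Z)-4-(benzyloxy)-3-methylbut-2-enoate, via alkenylcuprate 4 (not isolated)
Conditions: Me2CuLi (from MeLi and CuI), THF, −78 °C; MeOH at −78 °C, then aq NH4Cl
Reagents that add atoms: lithium dimethylcuprate, [Li+].C[Cu-]C (made in the flask from methyllithium, [Li]C, and CuI)
Why: Conjugate syn-carbocupration of an ynoate: methyl and copper add to the same side of the triple bond, the alkenylcopper species keeps its configuration at −78 °C and is protonated with retention, so CH2OBn ends up cis to the ester (Z) by mechanism.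

Step 3
Reactants: 5 methyl (Z)-4-(benzyloxy)-3-methylbut-2-enoate
Product: 6 (Z)-4-(benzyloxy)-N-methoxy-N,3-dimethylbut-2-enamide
Conditions: MeNH(OMe)·HCl, i-PrMgCl, THF, −20 °C
Reagents that add atoms: N,O-dimethylhydroxylamine hydrochloride, CNOC.Cl
Why: Ester aminolysis by the chloromagnesium amide (Weinreb amide formation); the low temperature and the β,β-disubstituted acceptor suppress conjugate addition, and the double bond geometry is not touched.

Step 4
Reactants: 6 (Z)-4-(benzyloxy)-N-methoxy-N,3-dimethylbut-2-enamide
Product: 7 (Z)-5-(benzyloxy)-4-methylpent-3-en-2-one
Conditions: MeMgBr, THF, 0 °C; aq NH4Cl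
Reagents that add atoms: methylmagnesium bromide, C[Mg]Br
Why: Grignard addition to a Weinreb amide stops at the chelated tetrahedral adduct, which releases the methyl ketone only on work-up, so neither over-addition nor conjugate addition to the enone can occur.

Step 5
Reactants: 7 (Z)-5-(benzyloxy)-4-methylpent-3-en-2-one
Product: 9 (3Z)-5-(benzyloxy)-4-methyl-2-(tert-butyldimethylsilyloxy)penta-1,3-diene, via lithium enolate 8 (not isolated)
Conditions: LDA (from i-Pr2NH and n-BuLi), THF, −78 °C; TBSCl, DMPU, −78 to 0 °C
Reagents that add atoms: tert-butyldimethylsilyl chloride, CC(C)(C)[Si](C)(C)Cl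
Why: Kinetic deprotonation of an enone by a lithium amide at −78 °C removes an α′-methyl proton and not a γ-proton, so the trisubstituted double bond keeps its Z geometry; O-silylation of the cross-conjugated enolate gives the 2-silyloxy diene.

Step 6
Reactants: 9 (3Z)-5-(benzyloxy)-4-methyl-2-(tert-butyldimethylsilyloxy)penta-1,3-diene (1.5 equiv); 10 2,6-dimethyl-1,4-benzoquinone
Product: 11 cis-fused Diels–Alder adduct (ring A C2=C3 silyl enol ether, ring B 7-ene-6,9-dione; 10β-methyl, 5β-H, 4β-CH2OBn, 4α-methyl)
Conditions: (R)-B-(o-tolyl)oxazaborolidine of α,α-diphenylprolinol (20 mol %), Tf2NH (18 mol %), CH2Cl2, −78 to −50 °C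
Reagents that add atoms: none
Why: The protonated oxazaborolidine binds the C6 carbonyl of 10 (flanked by two C–H; the C9 carbonyl between the methyl-bearing carbons is too hindered) on the lone pair syn to C5–H, which lowers the LUMO and makes the methyl-bearing C10 the electrophilic β-carbon; the two C=C bonds of 10 are equivalent, so there is no site problem. The nucleophilic CH2 terminus of 9 (C1, the β-carbon of the silyl enol ether) bonds to C10 and the disubstituted terminus C4 bonds to C5 in a concerted but asynchronous endo [4+2] cycloaddition, the known Lewis-acid-catalysed Diels–Alder reaction of benzoquinones with 2-silyloxy dienes, rendered enantioselective by chiral boron Lewis acids of this type. Ring A closes as the six-membered ring of the cycloaddition itself, both σ bonds forming suprafacially on diene and dienophile. C10 and C5 come out cis because the geometry of the dienophile is retained. C4 is set by the Z geometry of 9 together with the endo rule: the inside CH2OBn lands on the face of ring A that carries H5 and the C10 methyl. The absolute configuration of all three centres is set by the catalyst, whose aryl group covers one face of the bound C5=C10 bond. The step needs regio-, endo- and face selectivity and needs cycloaddition to outrun protodesilylation of 9: regiochemistry follows from the binding site and from the matched polarisation of 9 (the 2-silyloxy group and the C4 substituents both raise the coefficient at C1), endo selectivity from secondary overlap with the quinone carbonyls, and rate from the doubly activated quinone and from the 2-silyloxy group, which disfavours the s-trans form of 9. Each new bond joins a fully substituted carbon to a less substituted one (C1H2 to C10, C4 to C5H), so the two quaternary carbons are not pressed against each other in the transition state.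

Step 7
Reactants: 11 cis-fused Diels–Alder adduct
Product: 12 trans-fused ene-dione (5α-H epimer of 11)
Conditions: DBU (0.3 equiv), CH2Cl2, 23 °C
Reagents that add atoms: none
Why: Base-catalysed epimerisation through the C6 enolate; C5–H is the only enolisable sp3 C–H of the ene-dione, and the trans-fused isomer is expected to be favoured as in 4,4,10-trisubstituted 6-oxodecalins, so C5 is set under thermodynamic control while the silyl enol ether tolerates the amidine base.

Step 8
Reactants: 12 trans-fused ene-dione
Product: 14 C9 enol triflate (C8=C9–OTf, C6 ketone, C7H2), via potassium enolate 13 (not isolated)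
Conditions: K[HB(s-Bu)3] (1.0 equiv), THF, −78 °C; N-(5-chloropyridin-2-yl)triflimide, −78 to −30 °C
Reagents that add atoms: N-(5-chloropyridin-2-yl)-N-(trifluoromethylsulfonyl)trifluoromethanesulfonamide, FC(F)(F)S(=O)(=O)N(c1ccc(Cl)cn1)S(=O)(=O)C(F)(F)F
Why: Reductive enolate trapping: the bulky borohydride adds hydride in conjugate fashion to C7, the only unsubstituted β-carbon of the ene-dione (C8 bears the methyl), which creates the C9 enolate regiospecifically; O-triflation fixes the future C8=C9 double bond while the C6 carbonyl stays a ketone.

Step 9
Reactants: 15 3-bromofuran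
Product: 17 2-(furan-3-yl)ethanol, via 3-furyllithium 16 (not isolated)
Conditions: n-BuLi, THF, −78 °C; ethylene oxide, BF3·OEt2, −78 °C
Reagents that add atoms: ethylene oxide, C1CO1
Why: Bromine–lithium exchange at −78 °C, below the temperature at which 3-furyllithium isomerises to the 2-lithio species, followed by BF3-assisted opening of the epoxide.

Step 10
Reactants: 17 2-(furan-3-yl)ethanol
Product: 18 3-(2-iodoethyl)furan
Conditions: I2, PPh3, imidazole, CH2Cl2, 0 °C to rt
Reagents that add atoms: iodine, II
Why: Appel-type iodination of a primary alcohol under neutral conditions that the furan tolerates.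

Step 11
Reactants: 14 C9 enol triflate; 18 3-(2-iodoethyl)furan
Product: 20 19-benzyloxy-2-(tert-butyldimethylsilyloxy)-15,16-epoxylabda-2,8,13(16),14-tetraen-6-one, via organozinc iodide 19 (not isolated)
Conditions: Zn dust, LiCl, THF, 40 °C; then 14, Pd(OAc)2 (5 mol %), SPhos (10 mol %), THF, 45 °C
Reagents that add atoms: none
Why: Negishi coupling: zinc inserts into the primary C–I bond and the alkylzinc couples with the enol triflate under palladium catalysis with a bulky biarylphosphine, which favours reductive elimination over β-hydride elimination; no base is present, so the C7 protons between ketone and alkene are left alone, and 2,6,6-trisubstituted cyclohexenyl triflates are established partners in such couplings.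

Step 12
Reactants: 20 19-benzyloxy-2-(tert-butyldimethylsilyloxy)-15,16-epoxylabda-2,8,13(16),14-tetraen-6-one
Product: 21 19-benzyloxy-15,16-epoxylabda-8,13(16),14-triene-2,6-dione
Conditions: TBAF, AcOH (1:1), THF, 0 °C
Reagents that add atoms: none
Why: Fluoride cleaves the Si–O bond of the enol ether and acetic acid protonates the enolate at once, releasing the C2 ketone under buffered conditions that neither shift the β,γ-unsaturated C6 ketone into conjugation nor harm the furan.

Step 13
Reactants: 21 19-benzyloxy-15,16-epoxylabda-8,13(16),14-triene-2,6-dione
Product: 22 15,16-epoxylabda-8,13(16),14-triene-2α,6α,19-triol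
Conditions: Li, NH3(l), THF, EtOH, −78 °C; NH4Cl
Reagents that add atoms: none
Why: Dissolving-metal reduction runs through ketyl and carbanion intermediates that are protonated under thermodynamic control and gives the equatorial 2α and 6α alcohols (the axial epimers would be 1,3-diaxial to C19 and the C10 methyl), whereas hydrides entering from the open α face would give the axial alcohols; the same electrons cleave the benzyl ether, and an isolated tetrasubstituted alkene and an alkylfuran are not reduced under these conditions.

Step 14
Reactants: 22 15,16-epoxylabda-8,13(16),14-triene-2α,6α,19-triol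
Product: 24 2α,6α,16,19-tetrahydroxylabda-8,13-dien-15,16-olide (γ-hydroxybutenolide; C16 epimers), via furan endoperoxide 23 (not isolated)
Conditions: O2, hν, rose bengal, i-Pr2NEt, CH2Cl2/MeOH, −78 °C
Reagents that add atoms: dioxygen, O=O
Why: [4+2] addition of singlet oxygen to the furan gives the endoperoxide, and the hindered amine removes the less hindered proton at C15 (Kornblum–DeLaMare-type fragmentation), so C15 becomes the lactone carbonyl and C16 the hemiacetal; at −78 °C the electron-rich furan reacts faster than the sterically shielded tetrasubstituted alkene, as is known for substrates that carry trimethylcyclohexenyl double bonds.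

Step 15
Reactants: 24 γ-hydroxybutenolide
Product: 26 2α,6α,19-trihydroxylabda-8,13-dien-15,16-olide (target), via hydroxy acid 25 (not isolated)
Conditions: NaBH4, EtOH, 0 °C; then aq HCl to pH 2
Reagents that add atoms: none
Why: In the basic medium the hydroxybutenolide opens to the formyl carboxylate, borohydride reduces the aldehyde, and acidification closes the (Z)-hydroxy acid to the butenolide; the isolated alkene and the alcohols are not affected.

## Compound list

1 | benzyl propargyl ether | C#CCOCc1ccccc1 | starting material
2 | lithium 3-(benzyloxy)prop-1-yn-1-ide | [Li]C#CCOCc1ccccc1 | intermediate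
3 | methyl 4-(benzyloxy)but-2-ynoate | COC(=O)C#CCOCc1ccccc1 | intermediate
4 | lithium alkenyl(methyl)cuprate from syn addition (Cu cis to the new methyl) | [Li+].COC(=O)/C([Cu-]C)=C(/C)COCc1ccccc1 | intermediate
5 | methyl (Z)-4-(benzyloxy)-3-methylbut-2-enoate | COC(=O)/C=C(/C)COCc1ccccc1 | intermediate
6 | (Z)-4-(benzyloxy)-N-methoxy-N,3-dimethylbut-2-enamide | CON(C)C(=O)/C=C(/C)COCc1ccccc1 | intermediate
7 | (Z)-5-(benzyloxy)-4-methylpent-3-en-2-one | CC(=O)/C=C(/C)COCc1ccccc1 | intermediate
8 | lithium (3Z)-5-(benzyloxy)-4-methylpenta-1,3-dien-2-olate | [Li+].[O-]C(=C)/C=C(/C)COCc1ccccc1 | intermediate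
9 | (3Z)-5-(benzyloxy)-4-methyl-2-(tert-butyldimethylsilyloxy)penta-1,3-diene | C=C(O[Si](C)(C)C(C)(C)C)/C=C(/C)COCc1ccccc1 | intermediate
10 | 2,6-dimethyl-1,4-benzoquinone | CC1=CC(=O)C=C(C)C1=O | starting material
11 | cis-fused adduct: ring A C2=C3 silyl enol ether, ring B 7-ene-6,9-dione, 10β-methyl, 5β-H, 4β-CH2OBn, 4α-methyl | CC1=CC(=O)[C@@H]2[C@@](C)(COCc3ccccc3)C=C(O[Si](C)(C)C(C)(C)C)C[C@]2(C)C1=O | intermediate
12 | trans-fused ene-dione: as 11 but 5α-H | CC1=CC(=O)[C@H]2[C@@](C)(COCc3ccccc3)C=C(O[Si](C)(C)C(C)(C)C)C[C@]2(C)C1=O | intermediate
13 | potassium C9 enolate (C8=C9–OK, C6 ketone, C7H2) | [K+].CC1=C([O-])[C@@]2(C)CC(O[Si](C)(C)C(C)(C)C)=C[C@](C)(COCc3ccccc3)[C@@H]2C(=O)C1 | intermediate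
14 | C9 enol triflate (C8=C9–OTf, C6 ketone; 10β-methyl, 5α-H, 4β-CH2OBn) | CC1=C(OS(=O)(=O)C(F)(F)F)[C@@]2(C)CC(O[Si](C)(C)C(C)(C)C)=C[C@](C)(COCc3ccccc3)[C@@H]2C(=O)C1 | intermediate
15 | 3-bromofuran | Brc1ccoc1 | starting material
16 | 3-furyllithium | [Li]c1ccoc1 | intermediate
17 | 2-(furan-3-yl)ethanol | OCCc1ccoc1 | intermediate
18 | 3-(2-iodoethyl)furan | ICCc1ccoc1 | intermediate
19 | [2-(furan-3-yl)ethyl]zinc iodide | I[Zn]CCc1ccoc1 | intermediate
20 | 19-benzyloxy-2-(tert-butyldimethylsilyloxy)-15,16-epoxylabda-2,8,13(16),14-tetraen-6-one | CC1=C(CCc2ccoc2)[C@@]2(C)CC(O[Si](C)(C)C(C)(C)C)=C[C@](C)(COCc3ccccc3)[C@@H]2C(=O)C1 | intermediate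
21 | 19-benzyloxy-15,16-epoxylabda-8,13(16),14-triene-2,6-dione | CC1=C(CCc2ccoc2)[C@@]2(C)CC(=O)C[C@](C)(COCc3ccccc3)[C@@H]2C(=O)C1 | intermediate
22 | 15,16-epoxylabda-8,13(16),14-triene-2α,6α,19-triol | CC1=C(CCc2ccoc2)[C@@]2(C)C[C@@H](O)C[C@](C)(CO)[C@@H]2[C@@H](O)C1 | intermediate
23 | furan endoperoxide of 22 (2,3,7-trioxabicyclo[2.2.1]hept-5-ene, diastereomers) | CC1=C(CCC2=CC3OOC2O3)[C@@]2(C)C[C@@H](O)C[C@](C)(CO)[C@@H]2[C@@H](O)C1 | intermediate
24 | 2α,6α,16,19-tetrahydroxylabda-8,13-dien-15,16-olide (C16 epimers) | CC1=C(CCC2=CC(=O)OC2O)[C@@]2(C)C[C@@H](O)C[C@](C)(CO)[C@@H]2[C@@H](O)C1 | intermediate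
25 | (13Z)-2α,6α,16,19-tetrahydroxylabda-8,13-dien-15-oic acid | CC1=C(CC/C(CO)=C/C(=O)O)[C@@]2(C)C[C@@H](O)C[C@](C)(CO)[C@@H]2[C@@H](O)C1 | intermediate
26 | 2α,6α,19-trihydroxylabda-8,13-dien-15,16-olide | CC1=C(CCC2=CC(=O)OC2)[C@@]2(C)C[C@@H](O)C[C@](C)(CO)[C@@H]2[C@@H](O)C1 | target

## Step count and least certain steps

Total: 15 steps. Longest linear sequence: 13 steps (steps 1–8 and 11–15); the side chain takes 2 steps (9 and 10).

**Step 6 (key step).** The acidic catalyst may desilylate the hindered diene before the slow cycloaddition takes place, or the addition may run stepwise (Mukaiyama–Michael), which would erode endo and face control because the disubstituted terminus closes late. Fallback: from 9 and 10 the cycloaddition is run with a mild achiral Lewis acid (Me2AlCl, CH2Cl2, −78 °C), which still binds the C6 carbonyl and should give the same regiochemistry and relative configuration as a racemate. This is 11 together with its mirror image, the enantiomeric cis adduct F1. Epimerisation as in step 7 gives 12 together with the enantiomeric trans ene-dione F2, and the enantiomers are separated by preparative chromatography on a chiral stationary phase. The route is rejoined at 12.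

**Step 7.** The cis/trans equilibrium at C5 may not lie far enough on the trans side while ring A still holds the enol ether double bond, or the amidine may add reversibly to the ene-dione. Fallback: from 11, C5 is deprotonated irreversibly (KHMDS, THF, −78 °C) to the potassium C5=C6 dienolate F3, which is protonated kinetically with a bulky acid (2,6-di-tert-butylphenol) from the open α face. This gives 12 whatever the position of the equilibrium, and the route is rejoined at 12.

**Step 8.** Hydride may attack the C6 carbonyl directly, or proton transfer between the C9 enolate and the C5/C7 protons may scramble the enolate before triflation. Fallback: from 12, Luche reduction (NaBH4, CeCl3·7H2O, MeOH, −78 °C) of the less hindered C6 carbonyl gives the 6β-hydroxy enone F4. 3-(2-Lithioethyl)furan F5 (from 18 and t-BuLi, Et2O, −78 °C; 2.2 equiv) then adds to the only remaining carbonyl, C9, from the α face and gives the 6,9-diol F6. MnO2 (CH2Cl2) oxidises the secondary allylic alcohol to the 9-hydroxy enone F7. SmI2 (THF/MeOH, −78 °C) expels the C9 hydroxyl through the samarium dienolate, which is protonated at C7 and gives 20. The route is rejoined at 20, with steps 8 and 11 bypassed.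

**Step 11.** Oxidative addition and transmetalation at the hindered triflate may be slow enough for β-hydride elimination of the alkylpalladium species to take over, which would reduce the triflate. Fallback: from 14, a Stille coupling with vinyltributylstannane (Pd(PPh3)4, LiCl, THF, 60 °C), which is insensitive to hindrance at the triflate, gives the 9-vinyl diene F8. 9-BBN (THF, 0 °C to rt) hydroborates the terminal vinyl group faster than it reduces the hindered ketone and gives the alkylborane F9. Suzuki–Miyaura coupling of F9 with 15 (PdCl2(dppf), aq K3PO4, THF) forms the C12–C13 bond and gives 20.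

**Step 13.** Amide or alkoxide formed in the medium may shift C8=C9 into conjugation with the C6 carbonyl, after which the enone would be over-reduced, or the furan may be partly reduced. Fallback: from 21, SmI2 with H2O and Et3N (THF, 0 °C) reduces both ketones to the thermodynamic alcohols without touching furan or benzyl ether and gives the 19-O-benzyl 2α,6α-diol F10. The benzyl group is then removed with lithium 4,4′-di-tert-butylbiphenylide (THF, −78 °C) to give 22.

**Step 14.** An ene reaction of singlet oxygen at the C8=C9 double bond may compete with the furan cycloaddition. Fallback: from 22, C–H borylation ([Ir(OMe)(cod)]2, 4,4′-di-tert-butyl-2,2′-bipyridine, excess B2pin2, THF, 60 °C; O–B bonds hydrolysed on work-up) at the furan α-carbon remote from the chain (C15) gives the 15-boryl furan F11. Oxidation of the C–B bond (NaBO3·4H2O, THF/H2O) gives the 15-hydroxyfuran F12, which tautomerises to the butenolide. The route is rejoined at 26, with step 15 bypassed.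

## Further compounds

F1 | step 6 | enantiomer of cis adduct 11 | CC1=CC(=O)[C@H]2[C@](C)(COCc3ccccc3)C=C(O[Si](C)(C)C(C)(C)C)C[C@@]2(C)C1=O
F2 | step 6 | enantiomer of trans ene-dione 12 | CC1=CC(=O)[C@@H]2[C@](C)(COCc3ccccc3)C=C(O[Si](C)(C)C(C)(C)C)C[C@@]2(C)C1=O
F3 | step 7 | potassium C5=C6 dienolate of 11 | [K+].CC1=CC([O-])=C2[C@@](C)(COCc3ccccc3)C=C(O[Si](C)(C)C(C)(C)C)C[C@]2(C)C1=O
F4 | step 8 | 6β-hydroxy enone (C6 carbinol, C7=C8, C9 ketone) | CC1=C[C@@H](O)[C@H]2[C@@](C)(COCc3ccccc3)C=C(O[Si](C)(C)C(C)(C)C)C[C@]2(C)C1=O
F5 | step 8 | 3-(2-lithioethyl)furan | [Li]CCc1ccoc1
F6 | step 8 | 6β,9β-diol with 9α-furylethyl chain | CC1=C[C@@H](O)[C@H]2[C@@](C)(COCc3ccccc3)C=C(O[Si](C)(C)C(C)(C)C)C[C@]2(C)[C@]1(O)CCc1ccoc1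
F7 | step 8 | 9β-hydroxy-7-en-6-one with 9α-furylethyl chain | CC1=CC(=O)[C@H]2[C@@](C)(COCc3ccccc3)C=C(O[Si](C)(C)C(C)(C)C)C[C@]2(C)[C@]1(O)CCc1ccoc1
F8 | step 11 | 9-vinyl diene ketone | CC1=C(C=C)[C@@]2(C)CC(O[Si](C)(C)C(C)(C)C)=C[C@](C)(COCc3ccccc3)[C@@H]2C(=O)C1
F9 | step 11 | B-alkyl-9-borabicyclo[3.3.1]nonane from F8 | CC1=C(CCB2C3CCCC2CCC3)[C@@]2(C)CC(O[Si](C)(C)C(C)(C)C)=C[C@](C)(COCc3ccccc3)[C@@H]2C(=O)C1
F10 | step 13 | 19-benzyloxy-15,16-epoxylabda-8,13(16),14-triene-2α,6α-diol | CC1=C(CCc2ccoc2)[C@@]2(C)C[C@@H](O)C[C@](C)(COCc3ccccc3)[C@@H]2[C@@H](O)C1
F11 | step 14 | 15-(pinacolboryl) furan of 22 | CC1=C(CCc2coc(B3OC(C)(C)C(C)(C)O3)c2)[C@@]2(C)C[C@@H](O)C[C@](C)(CO)[C@@H]2[C@@H](O)C1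
F12 | step 14 | 15-hydroxyfuran tautomer of 26 | CC1=C(CCc2coc(O)c2)[C@@]2(C)C[C@@H](O)C[C@](C)(CO)[C@@H]2[C@@H](O)C1
A1 | alternative 1 | trans-fused 6α-nitro octalin with C8=C9 alkene | CC1=C(CCc2ccoc2)[C@@]2(C)C[C@@H](O[Si](C)(C)C(C)(C)C)C[C@](C)(COCc3ccccc3)[C@@H]2[C@@H]([N+](=O)[O-])C1
A2 | alternative 1 | open-chain nitro triene (E nitroalkene, E tetrasubstituted C9=C10) | C=C(C)/C(CCc1ccoc1)=C(\C)C[C@@H](O[Si](C)(C)C(C)(C)C)C[C@](C)(COCc1ccccc1)/C=C/[N+](=O)[O-]
A3 | alternative 2 | tris(methoxymethyl) ether of the furan-masked core | CC1=C(CCc2ccoc2)[C@@]2(C)C[C@@H](OCOC)C[C@](C)(COCOC)[C@@H]2[C@@H](OCOC)C1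
A4 | alternative 2 | thiepane 1,1-dioxide bridging C8 and C9 (C8, C9 epimers) | CC1S(=O)(=O)C(CCc2ccoc2)[C@@]2(C)C[C@@H](OCOC)C[C@](C)(COCOC)[C@@H]2[C@@H](OCOC)C1
A5 | alternative 3 | trans-decalin C2 ketone with C19 methyl ester on C4 | CC1=C(CCc2ccoc2)[C@@]2(C)CC(=O)C[C@](C)(C(=O)OC)[C@@H]2[C@@H](O[Si](C)(C)C(C)(C)C)C1
A6 | alternative 3 | ring B keto ester (acetonyl on C10, 2-propanoate on C5) | CC1=C(CCc2ccoc2)[C@@](C)(CC(C)=O)[C@H](C(C)C(=O)OC)[C@@H](O[Si](C)(C)C(C)(C)C)C1
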